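The E-configured C13=C14 alkene, which lies homoallylic to the C16–O stereocentre of the butenolide ring, is the feature on which the route rests. The side chain is cut at C14–C15 and at the C13 methyl, and both bonds are made in one flask: zirconium-catalysed syn-methylalumination of a terminal alkyne, then opening of an enantiopure epoxide by the alkenylalanate. This joins the larixol-derived decalin (rings A and B) to the C15–C16 unit, fixes the alkene geometry and brings in C16 with its configuration intact. The precursor is a 9-butynyl decalin with O6 and O8 as silyl ethers and the C18 oxygen as a PMB ether, so that C18 can later be oxidised while O6 stays blocked and cannot lactonise.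

Key step: step 12

Remark: labdane numbering is used for the decalin (C17 on C8, C18 = 4α substituent, C19 = 4β methyl, C20 on C10), the side chain is counted C11 to C16 outward from C9, and compounds 1 and 14 are taken as catalogue materials.

**Route**

Step 1
Reactants: 1 larixol, (13S)-labda-8(17),14-diene-6α,13-diol
Product: 2 methyl ketone 6α-hydroxy-14,15-dinorlabd-8(17)-en-13-one
Conditions: KMnO4, MgSO4, acetone/H2O, 0 °C → rt
Reagents that add atoms: none
Why: Permanganate degradation of a tertiary vinyl carbinol (dihydroxylation of the vinyl group, glycol cleavage and loss of C14 and C15 as CO2) is established for labdane side chains and should leave the hindered C8=C17 alkene, the 6α-OH and every ring stereocentre untouched.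

Step 2
Reactants: 2 methyl ketone
Product: 3 spiro-epoxide 8α,17-epoxy-6α-hydroxy-14,15-dinorlabdan-13-one
Conditions: mCPBA, NaHCO3, CH2Cl2, 0 °C
Reagents that add atoms: 3-chloroperoxybenzoic acid, OOC(=O)c1cccc(Cl)c1
Why: Prilezhaev epoxidation of the 1,1-disubstituted alkene is faster than Baeyer–Villiger attack on the ketone, and the peracid should approach the α face because the β face is screened by the axial C20 methyl, which sets C8 with oxygen α.

Step 3
Reactants: 3 spiro-epoxide
Product: 6 tetrahydrofuran ether 6α,18:8α,17-diepoxy-14,15-dinorlabdan-13-one, via 6α-hypoiodite 4 (not isolated), via 18-iodo alcohol 5 (not isolated)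
Conditions: PhI(OAc)2, I2, NaHCO3, cyclohexane, hν (tungsten lamp), 35 °C
Reagents that add atoms: none
Why: In this Suárez hypoiodite reaction the 6α-alkoxy radical lies about 2.5 Å from the equatorial 4α-methyl carbon (C18) and about 3.5 Å from the axial C19, so 1,5-hydrogen transfer, iodine capture and oxidative displacement should close the ether onto C18 alone, making C4 a stereocentre with its CH2O arm α.

Step 4
Reactants: 6 tetrahydrofuran ether
Product: 7 γ-lactone 8α,17-epoxy-13-oxo-14,15-dinorlabdan-18,6α-olide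
Conditions: RuCl3·xH2O (cat.), NaIO4, EtOAc/MeCN/pH 7 phosphate buffer, rt
Reagents that add atoms: sodium periodate, [Na+].[O-]I(=O)(=O)=O (oxygen relayed by RuO4)
Why: RuO4 oxidation of a cyclic ether to the lactone should occur at the exposed C18 methylene and not at the C6 methine, whose β-hydrogen is flanked by the axial C19 and C20 methyls, while the buffer protects the spiro-epoxide.

Step 5
Reactants: 7 γ-lactone
Product: 9 alkyne lactone with a 9β-(but-3-ynyl) chain, via enol diethyl phosphate 8 (not isolated)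
Conditions: LiN(iPr)2 (1.1 equiv), THF, −78 °C; ClP(O)(OEt)2, −78 → 0 °C; then added to LiN(iPr)2 (2.5 equiv), THF, −78 → 0 °C; NH4Cl (aq) at 0 °C
Reagents that add atoms: none
Why: The enol phosphate route from a methyl ketone to a terminal alkyne (kinetic deprotonation at CH3, O-phosphorylation, amide-induced β-elimination) should tolerate the lactone, which has no α-hydrogen and a hindered carbonyl on quaternary C4, and the epoxide, which the amide does not isomerise below 0 °C.

Step 6
Reactants: 9 alkyne lactone
Product: 10 alkyne triol (6α-OH, 8α-OH, 18-OH)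
Conditions: LiAlH4, THF, 0 → 50 °C; Fieser work-up
Reagents that add atoms: none
Why: One hydride reagent reduces the lactone to the 6α,18-diol and opens the spiro-epoxide by SN2 attack at its CH2 carbon, which leaves the oxygen α on C8 and creates the 8β-methyl, while an isolated terminal alkyne is not reduced under these conditions.

Step 7
Reactants: 10 alkyne triol
Product: 11 18-O-PMB ether diol
Conditions: NaH (1.05 equiv), 4-methoxybenzyl chloride (1.05 equiv), Bu4NI (cat.), THF/DMF, 0 °C → rt
Reagents that add atoms: 4-methoxybenzyl chloride, COc1ccc(CCl)cc1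
Why: Williamson etherification should select the primary C18 alkoxide over the peri-hindered secondary O6 and the tertiary O8, and the acid-stable, oxidatively removable PMB group is what later lets C18 be unmasked and oxidised while O6 is still silylated.

Step 8
Reactants: 11 18-O-PMB ether diol
Product: 13 protected alkyne (18-O-PMB; 6-O-TBS; 8-O-TES), via 6-O-TBS ether 12 (not isolated)
Conditions: TBSOTf (1.3 equiv), 2,6-lutidine, CH2Cl2, −78 → −20 °C; then TESOTf (2 equiv), 0 °C → rt
Reagents that add atoms: tert-butyldimethylsilyl triflate, CC(C)(C)[Si](C)(C)OS(=O)(=O)C(F)(F)F; triethylsilyl triflate, CC[Si](CC)(CC)OS(=O)(=O)C(F)(F)F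
Why: In this silyl triflate silylation the bulkier TBSOTf should react at low temperature only with the secondary 6α-OH, after which the smaller TESOTf caps the tertiary 8α-OH, so that no hydroxyl is left to consume Al(CH3)3 or to add to the C13=C14 alkene later.

Step 9
Reactants: 14 2-(2-bromoethyl)-2-methyl-1,3-dioxolane
Product: 15 2-methyl-2-vinyl-1,3-dioxolane
Conditions: KOtBu, THF, 0 °C → rt; distillation
Reagents that add atoms: none
Why: E2 dehydrobromination of the primary bromide by the hindered, weakly nucleophilic tert-butoxide should give the vinyl ketal, the dioxolane being inert to base.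

Step 10
Reactants: 15 2-methyl-2-vinyl-1,3-dioxolane
Product: 16 racemic 2-(2-methyl-1,3-dioxolan-2-yl)oxirane
Conditions: mCPBA, NaHCO3, CH2Cl2, 40 °C; distillation
Reagents that add atoms: 3-chloroperoxybenzoic acid, OOC(=O)c1cccc(Cl)c1
Why: Prilezhaev epoxidation of the only alkene present should proceed, slowly because the vinyl group is electron-poor, while the bicarbonate buffer keeps the ketal intact; the racemate is resolved in step 11.

Step 11
Reactants: 16 racemic epoxide
Product: 17 (R)-2-(2-methyl-1,3-dioxolan-2-yl)oxirane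
Conditions: (S,S)-(salen)Co(OAc) (trivalent cobalt; salen = N,N'-bis(3,5-di-tert-butylsalicylidene)-1,2-cyclohexanediamine dianion, 1 mol%), H2O (0.55 equiv), THF, 0 °C → rt; distillation from the diol
Reagents that add atoms: none
Why: In the Jacobsen hydrolytic kinetic resolution the (S,S) catalyst should hydrolyse the (S)-epoxide and leave the enantiomer that corresponds in space to (S)-propylene oxide, which is R here because the ketal carbon outranks the ring CH2; the sense is to be confirmed on a ring-opened sample (Mosher ester) before use.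

Step 12
Reactants: 13 protected alkyne; 17 (R)-epoxide
Product: 20 E-homoallylic alcohol with ketal-masked methyl ketone (16R), via alkenyldimethylalane 18 (not isolated), via lithium alkenylalanate 19 (not isolated)
Conditions: Al(CH3)3 (3 equiv), (C5H5)2ZrCl2 (0.5 equiv, tetravalent zirconium), ClCH2CH2Cl, 0 °C → rt; volatiles removed in vacuo; hexane, n-BuLi, 0 °C; then 17 (2 equiv), THF, 0 °C → rt; aqueous KNaC4H4O6
Reagents that add atoms: trimethylaluminium, C[Al](C)C
Why: The (C5H5)2ZrCl2/Al(CH3)3 couple forms a methylzirconium–aluminium species that adds CH3 and metal syn across C13≡C14 through a four-centre transition state, methyl to the internal C13 and aluminium to the terminal C14, and n-BuLi then turns the alkenyldimethylalane into a lithium alanate whose alkenyl group attacks the CH2 carbon of 17 in an SN2 opening with retention at C14. The closest known reaction type is the Negishi zirconium-catalysed methylalumination of terminal alkynes followed by epoxide opening with the derived alkenylalanate. No ring is closed and no stereocentre is created: C16 is carried over unchanged from 17 because the new bond is made at the neighbouring CH2, and the E geometry follows from syn addition and retentive transfer. The step needs regioselective carbometalation, which the steric and electronic bias of a terminal alkyne secures, and attack at the unsubstituted epoxide carbon, which the quaternary ketal carbon beside the other terminus enforces. Chemoselectivity rests on the substrate carrying only ethers (PMB, TBS, TES) and on removing excess Al(CH3)3 before 17 is added, so that no free Lewis acid meets the dioxolane.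

Step 13
Reactants: 20 E-homoallylic alcohol with ketal
Product: 21 (16R)-α-hydroxy methyl ketone
Conditions: PPTS, acetone/H2O (10:1), 50 °C
Reagents that add atoms: water, O
Why: Ketal hydrolysis with a pyridinium acid should be mild enough to leave the PMB ether, the hindered secondary TBS ether, the tertiary TES ether and the trisubstituted alkene alone, and too weakly acidic to enolise the ketone toward C16.

Step 14
Reactants: 21 α-hydroxy methyl ketone
Product: 23 protected butenolide, via phosphoranylidene acetate 22 (not isolated)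
Conditions: Ph3P=C=C=O (1.5 equiv), toluene, 80 °C
Reagents that add atoms: (triphenylphosphoranylidene)ketene, O=C=C=P(c1ccccc1)(c1ccccc1)c1ccccc1
Why: In this Bestmann ylide butenolide synthesis the C16 hydroxyl adds to the ketene ylide and the resulting ester ylide closes by intramolecular Wittig reaction on the methyl ketone, forming the 4-methylbutenolide without an external base that could epimerise C16.

Step 15
Reactants: 23 protected butenolide
Product: 24 C18 primary alcohol
Conditions: DDQ, CH2Cl2/pH 7 buffer, 0 °C → rt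
Reagents that add atoms: none
Why: Oxidative PMB cleavage by DDQ (hydride abstraction from the electron-rich benzylic position, then hydrolysis) should free only the C18 hydroxyl, since the silyl ethers, the trisubstituted alkene and the butenolide do not react under buffered conditions.

Step 16
Reactants: 24 C18 primary alcohol
Product: 25 C18 aldehyde
Conditions: Dess–Martin periodinane, NaHCO3, CH2Cl2, rt
Reagents that add atoms: none
Why: Dess–Martin oxidation of the single free, neopentyl primary alcohol gives the non-enolisable C18 aldehyde under neutral conditions, and no lactol can form because O6 is silylated.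

Step 17
Reactants: 25 C18 aldehyde
Product: 26 C18 carboxylic acid (6-O-TBS; 8-O-TES)
Conditions: NaClO2, NaH2PO4, 2-methyl-2-butene, t-BuOH/H2O, rt
Reagents that add atoms: sodium chlorite, [Na+].[O-]Cl=O
Why: Pinnick oxidation converts the hindered aldehyde into the acid at about pH 4, with 2-methyl-2-butene scavenging HOCl so that the C13=C14 alkene and the butenolide are not chlorinated and the silyl ethers stay on.

Step 18
Reactants: 26 C18 carboxylic acid
Product: 27 target, CNP0387770.1
Conditions: HF·pyridine, pyridine, THF, 0 °C → rt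
Reagents that add atoms: none
Why: Fluoride-mediated desilylation in a pyridine-buffered medium removes both silyl ethers without acid strong enough to lactonise the 6α-hydroxy acid or to add the 8α-OH to the C13=C14 alkene, and without base that would touch the butenolide or C16.

**Compound list**

1 | larixol, (13S)-labda-8(17),14-diene-6α,13-diol | C=C[C@@](C)(O)CC[C@@H]1[C@@]2(C)CCCC(C)(C)[C@@H]2[C@@H](O)CC1=C | starting material
2 | 6α-hydroxy-14,15-dinorlabd-8(17)-en-13-one (9β-(3-oxobutyl) decalin) | CC(=O)CC[C@@H]1[C@@]2(C)CCCC(C)(C)[C@@H]2[C@@H](O)CC1=C | intermediate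
3 | 8α,17-epoxy-6α-hydroxy-14,15-dinorlabdan-13-one (spiro-epoxide, oxygen α) | CC(=O)CC[C@@H]1[C@@]2(C)CCCC(C)(C)[C@@H]2[C@@H](O)C[C@]13CO3 | intermediate
4 | 6α-hypoiodite of 3 (not isolated) | CC(=O)CC[C@@H]1[C@@]2(C)CCCC(C)(C)[C@@H]2[C@@H](OI)C[C@]13CO3 | intermediate
5 | 8α,17-epoxy-6α-hydroxy-18-iodo-14,15-dinorlabdan-13-one (not isolated) | CC(=O)CC[C@@H]1[C@@]2(C)CCC[C@@](C)(CI)[C@@H]2[C@@H](O)C[C@]13CO3 | intermediate
6 | 6α,18:8α,17-diepoxy-14,15-dinorlabdan-13-one (tetrahydrofuran from O6 to C18) | CC(=O)CC[C@@H]1[C@@]2(C)CCC[C@@](C)(CO4)[C@@H]2[C@@H]4C[C@]13CO3 | intermediate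
7 | 8α,17-epoxy-13-oxo-14,15-dinorlabdan-18,6α-olide | CC(=O)CC[C@@H]1[C@@]2(C)CCC[C@@](C)(C(=O)O4)[C@@H]2[C@@H]4C[C@]13CO3 | intermediate
8 | enol diethyl phosphate of 7 at the terminal position (not isolated) | C=C(OP(=O)(OCC)OCC)CC[C@@H]1[C@@]2(C)CCC[C@@](C)(C(=O)O4)[C@@H]2[C@@H]4C[C@]13CO3 | intermediate
9 | 9β-(but-3-ynyl) decalin with 8α,17-epoxide and 18,6α-lactone | C#CCC[C@@H]1[C@@]2(C)CCC[C@@](C)(C(=O)O4)[C@@H]2[C@@H]4C[C@]13CO3 | intermediate
10 | 9β-(but-3-ynyl) decalin 6α,8α,18-triol | C#CCC[C@@H]1[C@@]2(C)CCC[C@@](C)(CO)[C@@H]2[C@@H](O)C[C@@]1(C)O | intermediate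
11 | 18-O-(4-methoxybenzyl) ether of 10 | C#CCC[C@@H]1[C@@]2(C)CCC[C@@](C)(COCc3ccc(OC)cc3)[C@@H]2[C@@H](O)C[C@@]1(C)O | intermediate
12 | 18-O-PMB, 6-O-TBS, 8-hydroxy alkyne (not isolated) | C#CCC[C@@H]1[C@@]2(C)CCC[C@@](C)(COCc3ccc(OC)cc3)[C@@H]2[C@@H](O[Si](C)(C)C(C)(C)C)C[C@@]1(C)O | intermediate
13 | 18-O-PMB, 6-O-TBS, 8-O-TES alkyne (precursor of the key step) | C#CCC[C@@H]1[C@@]2(C)CCC[C@@](C)(COCc3ccc(OC)cc3)[C@@H]2[C@@H](O[Si](C)(C)C(C)(C)C)C[C@@]1(C)O[Si](CC)(CC)CC | intermediate
14 | 2-(2-bromoethyl)-2-methyl-1,3-dioxolane | CC1(CCBr)OCCO1 | starting material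
15 | 2-methyl-2-vinyl-1,3-dioxolane | CC1(C=C)OCCO1 | intermediate
16 | racemic 2-(2-methyl-1,3-dioxolan-2-yl)oxirane | CC1(OCCO1)C1CO1 | intermediate
17 | (R)-2-(2-methyl-1,3-dioxolan-2-yl)oxirane | CC1(OCCO1)[C@H]1CO1 | intermediate
18 | (E)-alkenyldimethylalane, Al on C14 cis to the C13 methyl (not isolated) | C/C(CC[C@@H]1[C@@]2(C)CCC[C@@](C)(COCc3ccc(OC)cc3)[C@@H]2[C@@H](O[Si](C)(C)C(C)(C)C)C[C@@]1(C)O[Si](CC)(CC)CC)=C\[Al](C)C | intermediate
19 | lithium butyl(dimethyl)alkenylalanate (not isolated) | C/C(CC[C@@H]1[C@@]2(C)CCC[C@@](C)(COCc3ccc(OC)cc3)[C@@H]2[C@@H](O[Si](C)(C)C(C)(C)C)C[C@@]1(C)O[Si](CC)(CC)CC)=C\[Al-](C)(C)CCCC.[Li+] | intermediate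
20 | (13E,16R)-homoallylic alcohol with 2-methyl-1,3-dioxolane on C16 (product of the key step) | C/C(CC[C@@H]1[C@@]2(C)CCC[C@@](C)(COCc3ccc(OC)cc3)[C@@H]2[C@@H](O[Si](C)(C)C(C)(C)C)C[C@@]1(C)O[Si](CC)(CC)CC)=C\C[C@@H](O)C1(C)OCCO1 | intermediate
21 | (13E,16R)-16-hydroxy methyl ketone | C/C(CC[C@@H]1[C@@]2(C)CCC[C@@](C)(COCc3ccc(OC)cc3)[C@@H]2[C@@H](O[Si](C)(C)C(C)(C)C)C[C@@]1(C)O[Si](CC)(CC)CC)=C\C[C@@H](O)C(C)=O | intermediate
22 | 16-O-(triphenylphosphoranylidene)acetate of 21 (not isolated) | C/C(CC[C@@H]1[C@@]2(C)CCC[C@@](C)(COCc3ccc(OC)cc3)[C@@H]2[C@@H](O[Si](C)(C)C(C)(C)C)C[C@@]1(C)O[Si](CC)(CC)CC)=C\C[C@@H](OC(=O)C=P(c1ccccc1)(c1ccccc1)c1ccccc1)C(C)=O | intermediate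
23 | 4-methylbutenolide with 18-O-PMB, 6-O-TBS, 8-O-TES | C/C(CC[C@@H]1[C@@]2(C)CCC[C@@](C)(COCc3ccc(OC)cc3)[C@@H]2[C@@H](O[Si](C)(C)C(C)(C)C)C[C@@]1(C)O[Si](CC)(CC)CC)=C\C[C@H]1OC(=O)C=C1C | intermediate
24 | butenolide with free C18 hydroxyl (6-O-TBS, 8-O-TES) | C/C(CC[C@@H]1[C@@]2(C)CCC[C@@](C)(CO)[C@@H]2[C@@H](O[Si](C)(C)C(C)(C)C)C[C@@]1(C)O[Si](CC)(CC)CC)=C\C[C@H]1OC(=O)C=C1C | intermediate
25 | butenolide C18 aldehyde (6-O-TBS, 8-O-TES) | C/C(CC[C@@H]1[C@@]2(C)CCC[C@@](C)(C=O)[C@@H]2[C@@H](O[Si](C)(C)C(C)(C)C)C[C@@]1(C)O[Si](CC)(CC)CC)=C\C[C@H]1OC(=O)C=C1C | intermediate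
26 | butenolide C18 carboxylic acid (6-O-TBS, 8-O-TES) | C/C(CC[C@@H]1[C@@]2(C)CCC[C@@](C)(C(=O)O)[C@@H]2[C@@H](O[Si](C)(C)C(C)(C)C)C[C@@]1(C)O[Si](CC)(CC)CC)=C\C[C@H]1OC(=O)C=C1C | intermediate
27 | CNP0387770.1, (13E,16R)-6α,8α-dihydroxy butenolide 18-oic acid | CC1=CC(=O)O[C@@H]1C/C=C(\C)CC[C@@H]1[C@@]2(C)CCC[C@@](C)(C(=O)O)[C@@H]2[C@@H](O)C[C@@]1(C)O | target

**Step count and risks**

Total: 18 steps. Longest linear sequence: 15 steps (1 to 27 through steps 1–8 and 12–18); the epoxide branch (steps 9–11) has 3 steps.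

Steps most likely to fail:

1. Step 3. The hypoiodite conditions may open the spiro-epoxide through iodine or acetic acid, over-oxidise the substrate, or stall at the neopentyl iodide when ring closure to the ether is slow. Fallback: nitrite photolysis, which needs no iodine and no displacement. Setting out from 3, NOCl in pyridine at −20 °C should give the 6α-nitrite ester F1. Irradiation through Pyrex in benzene transfers NO to C18 by the same 1,5-hydrogen shift and gives the C18-nitroso alcohol F2, which tautomerises on warming in 2-propanol to the 18-oxime F3. TiCl3 (trivalent titanium) buffered with NH4OAc in aqueous dioxane reduces the oxime to the imine, whose hydrolysis gives the 18,6α-lactol F4. TEMPO with PhI(OAc)2 in CH2Cl2 oxidises F4 to lactone 7, where the route resumes; compound 6 and step 4 are bypassed.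

2. Step 12. Transfer of the alkenyl group from the alanate to the hindered, ketal-bearing epoxide may be slow, so that protonolysis to the simple alkene or ketal cleavage by residual aluminium Lewis acid takes over. Fallback: a stepwise union through an isolated alkenyl halide. Setting out from 13, the same methylalumination (via 18) is quenched with I2 in THF at −30 °C to give the E-alkenyl iodide F5. Halogen–lithium exchange with t-BuLi (2 equiv, Et2O, −78 °C) gives the alkenyllithium F6, which in the presence of BF3·OEt2 at −78 °C opens epoxide 17 at its CH2 terminus and returns to 20.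

3. Step 7. Alkylation may not discriminate cleanly between O18 and O6 (double etherification), or the neopentyl alkoxide may react sluggishly. Fallback: temporary acylation of the primary hydroxyl. Setting out from 10, pivaloyl chloride in pyridine at 0 °C should acylate only the primary hydroxyl to give the 18-pivalate F7. TBSOTf then TESOTf with 2,6-lutidine, as in step 8, give the 6-O-TBS pivalate F8 and then the bis-silyl pivalate F9. (i-Bu)2AlH in CH2Cl2 at −78 °C removes the pivalate to give the 18-alcohol F10. 4-Methoxybenzyl trichloroacetimidate with catalytic La(OTf)3 etherifies the only free hydroxyl without forming an alkoxide, so no silyl group migrates, and returns to 13.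

**Further compounds**

F1 | step 3 | 6α-nitrite ester of 3 | CC(=O)CC[C@@H]1[C@@]2(C)CCCC(C)(C)[C@@H]2[C@@H](ON=O)C[C@]13CO3
F2 | step 3 | 8α,17-epoxy-6α-hydroxy-18-nitroso-14,15-dinorlabdan-13-one | CC(=O)CC[C@@H]1[C@@]2(C)CCC[C@@](C)(CN=O)[C@@H]2[C@@H](O)C[C@]13CO3
F3 | step 3 | 8α,17-epoxy-6α-hydroxy-13-oxo-14,15-dinorlabdan-18-al oxime | CC(=O)CC[C@@H]1[C@@]2(C)CCC[C@@](C)(C=NO)[C@@H]2[C@@H](O)C[C@]13CO3
F4 | step 3 | 18,6α-lactol (cyclic hemiacetal of the 18-aldehyde with O6) | CC(=O)CC[C@@H]1[C@@]2(C)CCC[C@@](C)(C(O)O4)[C@@H]2[C@@H]4C[C@]13CO3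
F5 | step 12 | (E)-alkenyl iodide, iodine on C14 | C/C(CC[C@@H]1[C@@]2(C)CCC[C@@](C)(COCc3ccc(OC)cc3)[C@@H]2[C@@H](O[Si](C)(C)C(C)(C)C)C[C@@]1(C)O[Si](CC)(CC)CC)=C\I
F6 | step 12 | (E)-alkenyllithium, lithium on C14 | C/C(CC[C@@H]1[C@@]2(C)CCC[C@@](C)(COCc3ccc(OC)cc3)[C@@H]2[C@@H](O[Si](C)(C)C(C)(C)C)C[C@@]1(C)O[Si](CC)(CC)CC)=C\[Li]
F7 | step 7 | 18-O-pivalate of triol 10 | C#CCC[C@@H]1[C@@]2(C)CCC[C@@](C)(COC(=O)C(C)(C)C)[C@@H]2[C@@H](O)C[C@@]1(C)O
F8 | step 7 | 18-O-pivalate, 6-O-TBS, 8-hydroxy alkyne | C#CCC[C@@H]1[C@@]2(C)CCC[C@@](C)(COC(=O)C(C)(C)C)[C@@H]2[C@@H](O[Si](C)(C)C(C)(C)C)C[C@@]1(C)O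
F9 | step 7 | 18-O-pivalate, 6-O-TBS, 8-O-TES alkyne | C#CCC[C@@H]1[C@@]2(C)CCC[C@@](C)(COC(=O)C(C)(C)C)[C@@H]2[C@@H](O[Si](C)(C)C(C)(C)C)C[C@@]1(C)O[Si](CC)(CC)CC
F10 | step 7 | 18-hydroxy, 6-O-TBS, 8-O-TES alkyne | C#CCC[C@@H]1[C@@]2(C)CCC[C@@](C)(CO)[C@@H]2[C@@H](O[Si](C)(C)C(C)(C)C)C[C@@]1(C)O[Si](CC)(CC)CC
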